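A closed, stirred vessel at fixed volume and temperature holds free monomer and initiator, and free monomer passes into chains.

| setting | south-east | north | flask |
|---|---|---|---|
| free monomer | 0.28 M | 0.44 M | 0.20 M |
| initiator | 0.2 mol% | 0.2 mol% | 0.2 mol% |
| remark | run made earlier | run made earlier |  |
| time |  |  | 8.0 min |

| run | time / min | monomer in chains / % | free monomer / % |
|---|---|---|---|
| south-east | 1.33 | 17.3 | 82.0 |
| south-east | 2.50 | 32.0 | 67.5 |
| south-east | 4.00 | 47.0 | 52.0 |
| south-east | 5.00 | 54.0 | 44.7 |
| north | 0.417 | 8.9 | 92.0 |
| north | 0.833 | 17.2 | 82.2 |
| north | 2.00 | 38.4 | 60.7 |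
| north | 5.00 | 71.8 | 26.9 |

(readings scatter by 0.5 percentage points)

* average number of monomer units in a chain (chains begun, living or dead) at 8.0 min
* part of the free monomer that has reacted at 8.0 min

- the average divides the monomer in chains by the number of chains begun, living and dead together
- the earlier runs do not show the number of chains; that part of a forecast is a guess

Let y be the fraction of free monomer left and C its charge. The runs share one loading, so we try a pseudo-first-order decay with a rate proportional to C. The last readings give −ln y/(Ct) = 0.575 L mol⁻¹ min⁻¹ in the south-east run and 0.597 L mol⁻¹ min⁻¹ in the north run.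

But these include the first moments, so a small lag τ may hide in them. Slopes between two later readings cancel τ and give 0.589 L mol⁻¹ min⁻¹ and 0.617 L mol⁻¹ min⁻¹. A gap remains, but a scatter of 0.5 percentage points on the last south-east reading shifts the first value by 0.0160 L mol⁻¹ min⁻¹, so we read no trend into it. Their mean, κ = 0.603 L mol⁻¹ min⁻¹, is our reading of the decay rate of free monomer per molar charged at this loading.

Running the lines back gives a reading of τ = 0.138 min. It may differ in this flask, but the correction is worth just 0.64 points of conversion. With y = exp(−κC(t−τ)), we reckon c = 61.2%. The runs do not show the number of chains, so we reckon no dp.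

The forecast gives 59.5% and a dp of 290. Its c lies a little below ours, and of its chain count it warns: “poor efficiency raises dp, transfer lowers it”.

The flask gives c = 60.9% and dp = 2580, a factor of 8.90 above the forecast.

    free monomer + initiator → spent initiator (k = 0.358 L mol⁻¹ s⁻¹)
    2 free monomer → self-condensation product (k = 1.33 × 10⁻⁴ L mol⁻¹ s⁻¹)
    free monomer + initiator → living end + monomer in chains (k = 0.0467 L mol⁻¹ s⁻¹)
    free monomer + living end → monomer in chains + living end, rate k4*[living end]*[free monomer] (k = 42.6 L mol⁻¹ s⁻¹)

At 8.00 min this flask holds 4.62 × 10⁻⁵ M of living end from 4.00 × 10⁻⁴ M of initiator charged, while spent initiator stands at 0.177% of the free monomer charged. For a neighbour flask charged with 0.80 M, at the same loading and time, κ and τ give a free monomer fraction of 2.26%, and that flask holds 2.3%.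

The data are simulated for substances that don't exist.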